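**Retrosynthetic overview**
- The target is 3,5,3'-trihydroxy-7,4'-dimethoxy-6,8-diprenylflavone; the last operations are MOM removal and a chelation-controlled 5-O-demethylation.
- Ring C is the only ring made: Algar–Flynn–Oyamada oxidative cyclisation of a 2'-hydroxychalcone, itself from Claisen–Schmidt condensation of a diprenylated acetophenone (ring A) with MOM-protected isovanillin (ring B).
- The strategy rests on the two prenyl groups at C6 and C8 of ring A: each is a benzylic CH2 (C1'') bonded to a 2-methylprop-1-enyl unit (C2''=C3''), and they sit on the two equivalent open positions of a phloroglucinol-type ring, either side of the C7 methoxy group.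
- Both C1''–C2'' bonds are cut, giving a bis(chloromethyl)trimethoxyacetophenone and an isobutenylboronate; the two chloromethyl groups are put on 2',4',6'-trimethoxyacetophenone by two successive Blanc chloromethylations.

Key step: step 3

Remark on the chemistry: paraformaldehyde is counted as formaldehyde, "prenyl" means 3-methylbut-2-enyl, each chloromethylation consumes one formaldehyde and one HCl and the second needs more forcing conditions than the first, and the MOM ether is removed before the final demethylation so that warm protic acid never meets a free phenol ortho to a prenyl group.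

**Route**

Step 1
Reactants: 1 2',4',6'-trimethoxyacetophenone; 2 paraformaldehyde (formaldehyde)
Product: 3 3'-(chloromethyl)-2',4',6'-trimethoxyacetophenone
Conditions: (CH2O)n (1.1 equiv CH2O), HCl gas, AcOH, 15–20 °C; crude product used promptly
Reagents that add atoms: hydrogen chloride, Cl
Why: Blanc chloromethylation; C3' is ortho to two methoxy groups and para to the third while the acetyl group is twisted out of conjugation by its two ortho methoxy groups, so protonated formaldehyde should attack there and HCl should convert the benzylic alcohol into the chloride, with limited formaldehyde and low temperature holding the reaction at the first substitution.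

Step 2
Reactants: 3 3'-(chloromethyl)-2',4',6'-trimethoxyacetophenone; 2 paraformaldehyde (formaldehyde)
Product: 4 3',5'-bis(chloromethyl)-2',4',6'-trimethoxyacetophenone
Conditions: (CH2O)n (3 equiv CH2O), HCl gas, AcOH, 45–50 °C
Reagents that add atoms: hydrogen chloride, Cl
Why: Second Blanc chloromethylation at the one remaining ring position C5', still flanked by two methoxy groups; excess formaldehyde and HCl at higher temperature should overcome the inductive deactivation by the first CH2Cl group and keep chloromethylation ahead of diarylmethane formation, and the product has no free ring position left.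

Step 3
Reactants: 4 3',5'-bis(chloromethyl)-2',4',6'-trimethoxyacetophenone; 5 2-methylprop-1-enylboronic acid pinacol ester
Product: 6 2',4',6'-trimethoxy-3',5'-bis(3-methylbut-2-enyl)acetophenone
Conditions: 5 (3 equiv), Pd(PPh3)4 (5 mol %), K3PO4 (anhydrous, powdered, 6 equiv), dry degassed 1,4-dioxane, 90 °C, argon
Reagents that add atoms: none
Why: Zerovalent palladium adds oxidatively to a benzylic C–Cl bond to give a divalent benzylpalladium chloride, phosphate activates the alkenylboronate so that its 2-methylprop-1-enyl group passes to palladium through a Pd–O–B bridge, and reductive elimination forms the C1''–C2'' bond; the cycle runs once at the C3' and once at the C5' benzylic carbon. The closest known reaction type is the sp3–sp2 Suzuki–Miyaura coupling of benzylic halides with alkenylboronic esters. No ring is closed and no stereocentre is formed, and because the distal alkene carbon carries two methyl groups there is no E/Z question. The step needs cross-coupling to outrun benzyl–benzyl homocoupling and solvolysis of the methoxy-activated chlorides: the benzylpalladium intermediate has no β-hydrogen, the boronate is in excess, and dry dioxane with solid K3PO4 keeps water and hydroxide away. Because the olefin arrives preformed on an sp2 C–B bond it cannot transpose to the branched 1,1-dimethylallyl isomer and O-alkylation cannot occur, while the acetyl group, shielded by two ortho methoxy groups, should be left alone.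

Step 4
Reactants: 6 2',4',6'-trimethoxy-3',5'-bis(3-methylbut-2-enyl)acetophenone
Product: 7 2'-hydroxy-4',6'-dimethoxy-3',5'-bis(3-methylbut-2-enyl)acetophenone
Conditions: MgI2·OEt2 (1.5 equiv), THF, reflux; then aq. Na2S2O3, brief cold 1 M HCl
Reagents that add atoms: none
Why: Chelation-controlled aryl methyl ether cleavage; magnesium binds the ketone oxygen and one flanking methoxy oxygen, iodide removes that methyl group by SN2, and the resulting magnesium phenoxide chelate deactivates the second (equivalent) ortho methoxy group, while the C4' methoxy cannot chelate and the mild Lewis acid spares the prenyl olefins.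

Step 5
Reactants: 8 isovanillin (3-hydroxy-4-methoxybenzaldehyde)
Product: 9 4-methoxy-3-(methoxymethoxy)benzaldehyde
Conditions: MOMCl, i-Pr2NEt, CH2Cl2, 0 °C to rt
Reagents that add atoms: chloromethyl methyl ether, COCCl
Why: Williamson-type O-alkylation of the phenol by the reactive α-chloro ether (MOM protection), which leaves the aldehyde untouched.

Step 6
Reactants: 7 2'-hydroxy-4',6'-dimethoxy-3',5'-bis(3-methylbut-2-enyl)acetophenone; 9 4-methoxy-3-(methoxymethoxy)benzaldehyde
Product: 10 (E)-1-[2-hydroxy-4,6-dimethoxy-3,5-bis(3-methylbut-2-enyl)phenyl]-3-[4-methoxy-3-(methoxymethoxy)phenyl]prop-2-en-1-one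
Conditions: KOH (50% aq.), EtOH, rt; neutralise with aq. NH4Cl
Reagents that add atoms: none
Why: Claisen–Schmidt condensation; the methyl ketone enolate adds to the non-enolisable aldehyde and E1cB dehydration should give the thermodynamically preferred E-enone, with the base-stable MOM ether preventing a deactivating phenoxide on ring B.

Step 7
Reactants: 10 (E)-chalcone
Product: 12 3-hydroxy-5,7-dimethoxy-2-[4-methoxy-3-(methoxymethoxy)phenyl]-6,8-bis(3-methylbut-2-enyl)-4H-chromen-4-one, via racemic trans-dihydroflavonol 11 (not isolated)
Conditions: H2O2 (30% aq.), NaOH (2 M aq.), MeOH–THF, 0 °C to rt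
Reagents that add atoms: hydrogen peroxide, OO
Why: Algar–Flynn–Oyamada reaction; the 2'-phenoxide closes ring C by 6-endo oxa-Michael addition, the enolate is hydroxylated at C3 by hydrogen peroxide to the dihydroflavonol and this is oxidised on to the flavonol, which erases the two transient stereocentres, while nucleophilic alkaline peroxide does not epoxidise the electron-rich prenyl olefins.

Step 8
Reactants: 12 MOM-protected flavonol
Product: 13 3-hydroxy-2-(3-hydroxy-4-methoxyphenyl)-5,7-dimethoxy-6,8-bis(3-methylbut-2-enyl)-4H-chromen-4-one
Conditions: 3 M aq. HCl, MeOH–THF, 40 °C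
Reagents that add atoms: none
Why: Acid-catalysed acetal cleavage of the MOM ether through an oxocarbenium ion trapped by methanol, run while C5–O is still methylated so that no phenol ortho to a prenyl group is available for acid-mediated chroman formation.

Step 9
Reactants: 13 3,3'-dihydroxy-5,7,4'-trimethoxy-6,8-diprenylflavone
Product: 14 3,5-dihydroxy-2-(3-hydroxy-4-methoxyphenyl)-7-methoxy-6,8-bis(3-methylbut-2-enyl)-4H-chromen-4-one (target)
Conditions: MgI2·OEt2 (4 equiv), THF, 60 °C; then aq. Na2S2O3, brief cold 1 M HCl
Reagents that add atoms: none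
Why: Chelation-controlled demethylation; magnesium bridges the C4 carbonyl and the peri C5 methoxy oxygen and iodide removes that methyl group by SN2, whereas the C7 and C4' methoxy groups have no neighbouring carbonyl, and the non-protic conditions should not cyclise the new 5-OH onto the 6-prenyl group.

**Compound list**

1 | 2',4',6'-trimethoxyacetophenone | CC(=O)c1c(OC)cc(OC)cc1OC | starting material
2 | paraformaldehyde (formaldehyde) | C=O | starting material
3 | 3'-(chloromethyl)-2',4',6'-trimethoxyacetophenone | CC(=O)c1c(OC)c(CCl)c(OC)cc1OC | intermediate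
4 | 3',5'-bis(chloromethyl)-2',4',6'-trimethoxyacetophenone | CC(=O)c1c(OC)c(CCl)c(OC)c(CCl)c1OC | intermediate
5 | 2-methylprop-1-enylboronic acid pinacol ester | CC(C)=CB1OC(C)(C)C(C)(C)O1 | starting material
6 | 2',4',6'-trimethoxy-3',5'-bis(3-methylbut-2-enyl)acetophenone | CC(=O)c1c(OC)c(CC=C(C)C)c(OC)c(CC=C(C)C)c1OC | intermediate
7 | 2'-hydroxy-4',6'-dimethoxy-3',5'-bis(3-methylbut-2-enyl)acetophenone | CC(=O)c1c(O)c(CC=C(C)C)c(OC)c(CC=C(C)C)c1OC | intermediate
8 | isovanillin (3-hydroxy-4-methoxybenzaldehyde) | COc1ccc(C=O)cc1O | starting material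
9 | 4-methoxy-3-(methoxymethoxy)benzaldehyde | COCOc1cc(C=O)ccc1OC | intermediate
10 | (E)-1-[2-hydroxy-4,6-dimethoxy-3,5-bis(3-methylbut-2-enyl)phenyl]-3-[4-methoxy-3-(methoxymethoxy)phenyl]prop-2-en-1-one | COCOc1cc(/C=C/C(=O)c2c(O)c(CC=C(C)C)c(OC)c(CC=C(C)C)c2OC)ccc1OC | intermediate
11 | rac-(2R,3R)-3-hydroxy-5,7-dimethoxy-2-[4-methoxy-3-(methoxymethoxy)phenyl]-6,8-bis(3-methylbut-2-enyl)chroman-4-one (racemic trans-dihydroflavonol, one enantiomer drawn, not isolated) | COCOc1cc(ccc1OC)[C@@H]2[C@@H](O)C(=O)c3c(OC)c(CC=C(C)C)c(OC)c(CC=C(C)C)c3O2 | intermediate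
12 | 3-hydroxy-5,7-dimethoxy-2-[4-methoxy-3-(methoxymethoxy)phenyl]-6,8-bis(3-methylbut-2-enyl)-4H-chromen-4-one | COCOc1cc(-c2oc3c(CC=C(C)C)c(OC)c(CC=C(C)C)c(OC)c3c(=O)c2O)ccc1OC | intermediate
13 | 3-hydroxy-2-(3-hydroxy-4-methoxyphenyl)-5,7-dimethoxy-6,8-bis(3-methylbut-2-enyl)-4H-chromen-4-one | COc1ccc(-c2oc3c(CC=C(C)C)c(OC)c(CC=C(C)C)c(OC)c3c(=O)c2O)cc1O | intermediate
14 | 3,5-dihydroxy-2-(3-hydroxy-4-methoxyphenyl)-7-methoxy-6,8-bis(3-methylbut-2-enyl)-4H-chromen-4-one | COc1ccc(-c2oc3c(CC=C(C)C)c(OC)c(CC=C(C)C)c(O)c3c(=O)c2O)cc1O | target

**Step count**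

Total steps: 9. Longest linear sequence: 8 (steps 1, 2, 3, 4, 6, 7, 8, 9); step 5 is the side branch.

**Steps most likely to fail**

Step 3 (double benzylic Suzuki–Miyaura coupling). The strongly methoxy-activated benzylic chlorides may be lost to solvolysis or phosphate substitution, or may homocouple. The reaction may also stall after one coupling because the pinacol ester transmetalates slowly without water. The fallback sets out from 4 and returns at 6: a base-free Migita–Kosugi–Stille coupling with tributyl(2-methylprop-1-enyl)stannane (Pd(PPh3)4, CuI, toluene, 80 °C) should form the same two C1''–C2'' bonds under neutral conditions, where neither hydroxide nor water is present. No new compound lies on this path (F0).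

Step 7 (Algar–Flynn–Oyamada cyclisation). The 6'-methoxy group twists the enone, so ring closure may go through the 5-exo mode and lead to the aurone instead of the flavonol. The fallback sets out from 10 and returns at 13.
- The 2'-hydroxyl is protected (MOMCl, NaH, DMF, 0 °C) to give (E)-1-[2,4-dimethoxy-6-(methoxymethoxy)-3,5-bis(3-methylbut-2-enyl)phenyl]-3-[4-methoxy-3-(methoxymethoxy)phenyl]prop-2-en-1-one F1.
- Weitz–Scheffer epoxidation (H2O2, NaOH, MeOH–THF) should give the racemic trans-epoxide F2 without touching the prenyl olefins.
- Warm HCl in MeOH removes both MOM groups, and the freed 2'-phenol opens the epoxide at the benzylic carbon with inversion (6-endo) faster than it can add to the neighbouring prenyl group, giving the racemic trans-dihydroflavonol F3.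
- Dehydrogenation of F3 (air, KOH, MeOH) should give 13, which continues into step 9.

Step 1 (first Blanc chloromethylation). Compound 3 carries both a methoxy-activated benzylic chloride and a free nucleophilic ring position, so it may self-alkylate to diarylmethane oligomers during the reaction or on isolation. Substitution may also run on unevenly to mixtures, or the acid may cleave the acetyl group. The fallback sets out from 1 and returns at 4, bypassing 3.
- Ring bromination (NBS, 2.2 equiv, MeCN, rt) should give 3',5'-dibromo-2',4',6'-trimethoxyacetophenone F4.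
- Stille hydroxymethylation with (tributylstannyl)methanol (Pd(PPh3)4, dioxane, 100 °C) should give 3',5'-bis(hydroxymethyl)-2',4',6'-trimethoxyacetophenone F5.
- SOCl2 (cat. DMF, CH2Cl2, 0 °C) converts the diol into 4.

**Further compounds**

F0 | step 3 | none | none
F1 | step 7 | (E)-1-[2,4-dimethoxy-6-(methoxymethoxy)-3,5-bis(3-methylbut-2-enyl)phenyl]-3-[4-methoxy-3-(methoxymethoxy)phenyl]prop-2-en-1-one | COCOc1cc(/C=C/C(=O)c2c(OCOC)c(CC=C(C)C)c(OC)c(CC=C(C)C)c2OC)ccc1OC
F2 | step 7 | rac-trans-[2,4-dimethoxy-6-(methoxymethoxy)-3,5-bis(3-methylbut-2-enyl)phenyl]{3-[4-methoxy-3-(methoxymethoxy)phenyl]oxiran-2-yl}methanone (one enantiomer drawn) | COCOc1cc(ccc1OC)[C@@H]2O[C@H]2C(=O)c3c(OCOC)c(CC=C(C)C)c(OC)c(CC=C(C)C)c3OC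
F3 | step 7 | rac-(2R,3R)-3-hydroxy-2-(3-hydroxy-4-methoxyphenyl)-5,7-dimethoxy-6,8-bis(3-methylbut-2-enyl)chroman-4-one (one enantiomer drawn) | COc1ccc(cc1O)[C@@H]2[C@@H](O)C(=O)c3c(OC)c(CC=C(C)C)c(OC)c(CC=C(C)C)c3O2
F4 | step 1 | 3',5'-dibromo-2',4',6'-trimethoxyacetophenone | CC(=O)c1c(OC)c(Br)c(OC)c(Br)c1OC
F5 | step 1 | 3',5'-bis(hydroxymethyl)-2',4',6'-trimethoxyacetophenone | CC(=O)c1c(OC)c(CO)c(OC)c(CO)c1OC
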